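**Strategy.** The route rests on cutting the pyran ring F of the lower epigallocatechin unit at C4–C4a and O1–C8a. This separates the phloroglucinol-type ring D from the O1–C2–C3–C4 chain that carries both stereocentres, and neither bond touches a stereocentre. In the key step an ortho-fluoroaryllithium (future ring D) opens an enantiopure cis-2-aryl-3-allyloxyoxetane at C4 under strain release. The C2 alkoxide so freed then displaces fluoride at C8a in the same flask, a formal [3+3] annulation that leaves the aldol-derived cis configuration untouched. The benzylated epigallocatechin is then joined 4β→8 to an epicatechin C4 cation, both 3-hydroxyls are galloylated and fifteen benzyl ethers are hydrogenolysed.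

Key step: step 6

Remark on the chemistry: flavan numbering is used throughout. The upper (epicatechin) unit has rings A (benzo), C (pyran) and B (catechol); the lower (epigallocatechin) unit has rings D (benzo), F (pyran) and E (pyrogallol). The target is read as (2R,3R,4R) in the upper unit and (2R,3R) in the lower unit.

Step 1
Reactants: 1 5-fluororesorcinol (5-fluorobenzene-1,3-diol)
Product: 2 1,3-bis(benzyloxy)-5-fluorobenzene
Conditions: BnBr (2.3 equiv), K2CO3, DMF, 60 °C
Reagents that add atoms: benzyl bromide, BrCc1ccccc1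
Why: Williamson etherification of both phenols with benzyl bromide under carbonate base should proceed cleanly, the aryl fluoride being inert to these conditions.

Step 2
Reactants: 3 allyloxyacetic acid; 4 (S)-4-benzyloxazolidin-2-one
Product: 6 (S)-3-[2-(allyloxy)acetyl]-4-benzyloxazolidin-2-one, via mixed pivalic anhydride 5 (not isolated)
Conditions: PivCl, Et3N, THF, −20 °C; then 4, LiCl, −20 °C → rt
Reagents that add atoms: none
Why: N-acylation of the oxazolidinone through a mixed pivalic anhydride (LiCl/Et3N variant) should occur at the less hindered glycolyl carbonyl, the auxiliary stereocentre not being involved.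

Step 3
Reactants: 6; 7 3,4,5-tris(benzyloxy)benzaldehyde
Product: 9 (S)-4-benzyl-3-[(2S,3R)-2-(allyloxy)-3-hydroxy-3-[3,4,5-tris(benzyloxy)phenyl]propanoyl]oxazolidin-2-one, via Z boron enolate 8 (not isolated)
Conditions: Bu2BOTf, Et3N, CH2Cl2, −78 → 0 °C; 7, −78 → 0 °C; then pH 7 buffer, MeOH, 30% H2O2, 0 °C
Reagents that add atoms: none
Why: Evans syn glycolate aldol reaction, in which soft enolisation gives the Z boron enolate 8 and this should add to the aldehyde through a closed Zimmerman–Traxler chair on the enolate face opposite the benzyl group of the auxiliary, setting the 2S centre (future C3) and the 3R centre (future C2) in a syn relationship.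

Step 4
Reactants: 9
Product: 10 (1R,2R)-2-(allyloxy)-1-[3,4,5-tris(benzyloxy)phenyl]propane-1,3-diol
Conditions: LiBH4, MeOH (1.1 equiv), THF, 0 °C
Reagents that add atoms: none
Why: Reductive removal of the auxiliary with LiBH4 (chemoselective reduction of the exocyclic imide carbonyl) should give the 1,3-diol without touching either stereocentre or the allyl and benzyl ethers.

Step 5
Reactants: 10
Product: 12 (2R,3R)-3-(allyloxy)-2-[3,4,5-tris(benzyloxy)phenyl]oxetane, via primary monotosylate 11 (not isolated)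
Conditions: n-BuLi (1.0 equiv), THF, 0 °C; TsCl (1.0 equiv), 0 °C; n-BuLi (1.0 equiv), 0 → 45 °C
Reagents that add atoms: none
Why: One-pot oxetane synthesis from a 1,3-diol, in which the primary lithium alkoxide is sulfonylated selectively and the benzylic alkoxide then closes the four-membered ring by intramolecular Williamson etherification (4-exo-tet) at the CH2 carbon, so that both stereocentres are retained and the syn diol should map onto the cis-2,3-disubstituted oxetane.

Step 6
Reactants: 2; 12
Product: 15 (2R,3R)-3-(allyloxy)-5,7-bis(benzyloxy)-2-[3,4,5-tris(benzyloxy)phenyl]chromane (3-O-allyl-5,7,3',4',5'-penta-O-benzyl-(−)-epigallocatechin), via aryllithium 13 (not isolated), via lithium alkoxide 14 (not isolated)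
Conditions: 2 (1.5 equiv), n-BuLi (1.3 equiv), THF, −78 °C; 12, BF3·OEt2, −78 °C; then t-BuOH (0.3 equiv), KOt-Bu (4 equiv), DMPU, −78 → 60 °C
Reagents that add atoms: none
Why: Fluorine- and benzyloxy-directed ortho-lithiation of 2 gives 13, whose carbanion (future C4a) attacks the BF3-activated oxetane 12 in an SN2 ring opening at the unsubstituted C4 (C4–C4a bond, driven by release of the oxetane ring strain) to give alkoxide 14, and after exchange to the potassium alkoxide in DMPU the former oxetane oxygen on C2 adds to C8a and expels fluoride (O1–C8a bond). The closest known reaction types are the organolithium/BF3 opening of oxetanes and the alkoxide SNAr cyclisation of 2-alkyl-3,5-dialkoxyfluorobenzenes that closes flavan rings, here telescoped into a formal [3+3] annulation. Ring F closes by a six-membered intramolecular nucleophilic aromatic substitution (addition–elimination at the C–F carbon, 6-exo attack), while the oxetane ring is opened, not closed. No new stereocentre is formed, because C2 and C3 are carried over from 12 with retention (no bond to either is made or broken), so the cis-oxetane should become the 2,3-cis (2R,3R) flavan. The step needs lithiation between F and OBn (secured by the acidifying effect of fluorine together with coordination by the flanking ether oxygen), opening at C4 instead of benzylic C2 (primary carbon, SN2 conditions at −78 °C with the aryllithium present before BF3 is added) and closure through O1 only (the C3 oxygen is capped as its allyl ether, so no five-membered alternative exists).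

Step 7
Reactants: 15
Product: 17 (2R,3R)-5,7-bis(benzyloxy)-2-[3,4,5-tris(benzyloxy)phenyl]chroman-3-ol (5,7,3',4',5'-penta-O-benzyl-(−)-epigallocatechin), via prop-1-enyl ether 16 (not isolated)
Conditions: [Ir(cod)(PMePh2)2]PF6 (H2-activated, cat.), THF, rt; then 1 M aq. HCl, acetone, rt
Reagents that add atoms: none
Why: Iridium-hydride-catalysed isomerisation of the allyl ether to the prop-1-enyl ether followed by mild enol ether hydrolysis should free the 3-hydroxyl without affecting the benzyl ethers or the chroman stereocentres, and it would also cleave any propenyl ether already formed under the basic conditions of step 6.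

Step 8
Reactants: 18 (−)-epicatechin
Product: 19 (2R,3R)-5,7-bis(benzyloxy)-2-[3,4-bis(benzyloxy)phenyl]chroman-3-ol (5,7,3',4'-tetra-O-benzyl-(−)-epicatechin)
Conditions: BnBr (4.4 equiv), K2CO3, DMF, 0 °C → rt
Reagents that add atoms: benzyl bromide, BrCc1ccccc1
Why: Phenol-selective Williamson benzylation under carbonate base should leave the less acidic secondary 3-hydroxyl free and the C2 and C3 centres unchanged.

Step 9
Reactants: 19
Product: 20 (2R,3R,4S)-5,7-bis(benzyloxy)-2-[3,4-bis(benzyloxy)phenyl]-4-(2-ethoxyethoxy)chroman-3-ol (4β ether, 3,4-trans)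
Conditions: DDQ, 2-ethoxyethanol, CH2Cl2, rt
Reagents that add atoms: 2-ethoxyethanol, CCOCCO
Why: DDQ-mediated benzylic oxidation (hydride abstraction at C4 to the cation stabilised by ring A) with trapping by 2-ethoxyethanol anti to the 3-hydroxyl and 2-aryl groups should give the 3,4-trans ether, the new C4 centre being set by substrate control and ionised again in the next step.

Step 10
Reactants: 20; 17
Product: 21 5,7,3',4'-tetra-O-benzyl-(−)-epicatechin-(4β→8)-5,7,3',4',5'-penta-O-benzyl-(−)-epigallocatechin (upper unit 2R,3R,4R; lower unit 2R,3R; both 3-hydroxyls free)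
Conditions: TMSOTf (0.2 equiv), CH2Cl2, −78 → −40 °C; 17 in excess (3 equiv, surplus recovered)
Reagents that add atoms: none
Why: Lewis-acid-promoted ionisation of the C4 ether and Friedel–Crafts alkylation of the phloroglucinol-type ring D of 17 at C8 (the less hindered of its two nucleophilic positions) should form the interflavan bond, the new upper C4 centre (R, 4β) being set by attack anti to the C3 hydroxyl and the C2 aryl group of the cation.

Step 11
Reactants: 21; 22 3,4,5-tris(benzyloxy)benzoic acid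
Product: 24 bis-3-O-[3,4,5-tris(benzyloxy)benzoyl] ester of 21 (pentadeca-O-benzyl target), via acid chloride 23 (not isolated)
Conditions: 22 (4 equiv), (COCl)2, cat. DMF, CH2Cl2, rt, volatiles removed; then 21, DMAP, pyridine, CH2Cl2, 40 °C
Reagents that add atoms: none
Why: DMAP-catalysed acylation (nucleophilic catalysis) of both secondary 3-hydroxyls with the acid chloride made in the same flask should give the bis-gallate without touching any stereocentre.

Step 12
Reactants: 24
Product: 25 (−)-epicatechin 3-O-gallate-(4β→8)-(−)-epigallocatechin 3-O-gallate (CNP0296769.1)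
Conditions: H2 (1 atm), Pd(OH)2/C, THF/MeOH/H2O, rt
Reagents that add atoms: none
Why: Catalytic hydrogenolysis of the fifteen aryl benzyl ethers over Pd(OH)2/C should release all phenols while the two gallate esters, the interflavan bond and the five stereocentres stay intact.

**Compound list**

1 | 5-fluororesorcinol | Oc1cc(O)cc(F)c1 | starting material
2 | 1,3-bis(benzyloxy)-5-fluorobenzene | Fc1cc(OCc2ccccc2)cc(OCc2ccccc2)c1 | intermediate
3 | allyloxyacetic acid | C=CCOCC(=O)O | starting material
4 | (S)-4-benzyloxazolidin-2-one | O=C1N[C@@H](Cc2ccccc2)CO1 | starting material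
5 | allyloxyacetic pivalic anhydride | C=CCOCC(=O)OC(=O)C(C)(C)C | intermediate
6 | (S)-3-[2-(allyloxy)acetyl]-4-benzyloxazolidin-2-one | C=CCOCC(=O)N1[C@@H](Cc2ccccc2)COC1=O | intermediate
7 | 3,4,5-tris(benzyloxy)benzaldehyde | O=Cc1cc(OCc2ccccc2)c(OCc2ccccc2)c(OCc2ccccc2)c1 | starting material
8 | (Z)-dibutylboron enolate of 6 | C=CCO/C=C(\OB(CCCC)CCCC)N1[C@@H](Cc2ccccc2)COC1=O | intermediate
9 | (S)-4-benzyl-3-[(2S,3R)-2-(allyloxy)-3-hydroxy-3-[3,4,5-tris(benzyloxy)phenyl]propanoyl]oxazolidin-2-one | O[C@H](c1cc(OCc2ccccc2)c(OCc2ccccc2)c(OCc2ccccc2)c1)[C@H](OCC=C)C(=O)N1[C@@H](Cc2ccccc2)COC1=O | intermediate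
10 | (1R,2R)-2-(allyloxy)-1-[3,4,5-tris(benzyloxy)phenyl]propane-1,3-diol | O[C@H](c1cc(OCc2ccccc2)c(OCc2ccccc2)c(OCc2ccccc2)c1)[C@H](OCC=C)CO | intermediate
11 | (2R,3R)-2-(allyloxy)-3-hydroxy-3-[3,4,5-tris(benzyloxy)phenyl]propyl 4-methylbenzenesulfonate | O[C@H](c1cc(OCc2ccccc2)c(OCc2ccccc2)c(OCc2ccccc2)c1)[C@H](OCC=C)COS(=O)(=O)c1ccc(C)cc1 | intermediate
12 | (2R,3R)-3-(allyloxy)-2-[3,4,5-tris(benzyloxy)phenyl]oxetane (cis) | O1[C@H](c2cc(OCc3ccccc3)c(OCc3ccccc3)c(OCc3ccccc3)c2)[C@H](OCC=C)C1 | intermediate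
13 | [2,4-bis(benzyloxy)-6-fluorophenyl]lithium | [Li]c1c(F)cc(OCc2ccccc2)cc1OCc1ccccc1 | intermediate
14 | lithium (1R,2R)-2-(allyloxy)-3-[2,4-bis(benzyloxy)-6-fluorophenyl]-1-[3,4,5-tris(benzyloxy)phenyl]propan-1-olate (BF3-bound in the flask) | [Li+].[O-][C@H](c1cc(OCc2ccccc2)c(OCc2ccccc2)c(OCc2ccccc2)c1)[C@H](OCC=C)Cc1c(F)cc(OCc2ccccc2)cc1OCc1ccccc1 | intermediate
15 | (2R,3R)-3-(allyloxy)-5,7-bis(benzyloxy)-2-[3,4,5-tris(benzyloxy)phenyl]chromane | c1ccccc1COc1cc(OCc2ccccc2)c2c(c1)O[C@H](c1cc(OCc3ccccc3)c(OCc3ccccc3)c(OCc3ccccc3)c1)[C@H](OCC=C)C2 | intermediate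
16 | (2R,3R)-5,7-bis(benzyloxy)-3-[(E)-prop-1-enyloxy]-2-[3,4,5-tris(benzyloxy)phenyl]chromane | c1ccccc1COc1cc(OCc2ccccc2)c2c(c1)O[C@H](c1cc(OCc3ccccc3)c(OCc3ccccc3)c(OCc3ccccc3)c1)[C@H](O/C=C/C)C2 | intermediate
17 | (2R,3R)-5,7-bis(benzyloxy)-2-[3,4,5-tris(benzyloxy)phenyl]chroman-3-ol | c1ccccc1COc1cc(OCc2ccccc2)c2c(c1)O[C@H](c1cc(OCc3ccccc3)c(OCc3ccccc3)c(OCc3ccccc3)c1)[C@H](O)C2 | intermediate
18 | (−)-epicatechin, (2R,3R) | O[C@@H]1Cc2c(O)cc(O)cc2O[C@@H]1c1ccc(O)c(O)c1 | starting material
19 | (2R,3R)-5,7-bis(benzyloxy)-2-[3,4-bis(benzyloxy)phenyl]chroman-3-ol | O[C@@H]1Cc2c(OCc3ccccc3)cc(OCc3ccccc3)cc2O[C@@H]1c1ccc(OCc2ccccc2)c(OCc2ccccc2)c1 | intermediate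
20 | (2R,3R,4S)-5,7-bis(benzyloxy)-2-[3,4-bis(benzyloxy)phenyl]-4-(2-ethoxyethoxy)chroman-3-ol | O[C@@H]1[C@@H](OCCOCC)c2c(OCc3ccccc3)cc(OCc3ccccc3)cc2O[C@@H]1c1ccc(OCc2ccccc2)c(OCc2ccccc2)c1 | intermediate
21 | tetra-O-benzylepicatechin-(4β→8)-penta-O-benzylepigallocatechin, upper (2R,3R,4R), lower (2R,3R) | O[C@@H]1[C@@H](c2c(OCc3ccccc3)cc(OCc3ccccc3)c3c2O[C@H](c2cc(OCc4ccccc4)c(OCc4ccccc4)c(OCc4ccccc4)c2)[C@H](O)C3)c2c(OCc3ccccc3)cc(OCc3ccccc3)cc2O[C@@H]1c1ccc(OCc2ccccc2)c(OCc2ccccc2)c1 | intermediate
22 | 3,4,5-tris(benzyloxy)benzoic acid | O=C(O)c1cc(OCc2ccccc2)c(OCc2ccccc2)c(OCc2ccccc2)c1 | starting material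
23 | 3,4,5-tris(benzyloxy)benzoyl chloride | O=C(Cl)c1cc(OCc2ccccc2)c(OCc2ccccc2)c(OCc2ccccc2)c1 | intermediate
24 | bis-3-O-[3,4,5-tris(benzyloxy)benzoyl] ester of 21, upper (2R,3R,4R), lower (2R,3R) | O=C(O[C@@H]1[C@@H](c2c(OCc3ccccc3)cc(OCc3ccccc3)c3c2O[C@H](c2cc(OCc4ccccc4)c(OCc4ccccc4)c(OCc4ccccc4)c2)[C@H](OC(=O)c2cc(OCc4ccccc4)c(OCc4ccccc4)c(OCc4ccccc4)c2)C3)c2c(OCc3ccccc3)cc(OCc3ccccc3)cc2O[C@@H]1c1ccc(OCc2ccccc2)c(OCc2ccccc2)c1)c1cc(OCc2ccccc2)c(OCc2ccccc2)c(OCc2ccccc2)c1 | intermediate
25 | (−)-epicatechin 3-O-gallate-(4β→8)-(−)-epigallocatechin 3-O-gallate, upper (2R,3R,4R), lower (2R,3R) | O=C(O[C@@H]1[C@@H](c2c(O)cc(O)c3c2O[C@H](c2cc(O)c(O)c(O)c2)[C@H](OC(=O)c2cc(O)c(O)c(O)c2)C3)c2c(O)cc(O)cc2O[C@@H]1c1ccc(O)c(O)c1)c1cc(O)c(O)c(O)c1 | target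

**Step count and risks**

Total step count: 12. Longest linear sequence: 9 steps (steps 2, 3, 4, 5, 6, 7, 10, 11, 12).

Steps most likely to fail:

1. Step 6. The lithiation may occur in part at the position between the two benzyloxy groups. The BF3-bound oxetane may ionise at its benzylic carbon before the aryllithium attacks. The boron-bound alkoxide may fail to turn over to a free alkoxide, so that the substitution of fluoride stalls. The fallback sets out from 2 and 12 and comes back at 15. Compound 2 is brominated with NBS in MeCN at 0 °C, which should occur mainly at the position ortho to fluorine and para to a benzyloxy group, to give 1,5-bis(benzyloxy)-2-bromo-3-fluorobenzene F1. Bromine–lithium exchange (n-BuLi, THF, −78 °C) delivers 13 with the metal position fixed, and 13 opens 12 under BF3·OEt2 as before. Quenching with aqueous NH4Cl and chromatography give (1R,2R)-2-(allyloxy)-3-[2,4-bis(benzyloxy)-6-fluorophenyl]-1-[3,4,5-tris(benzyloxy)phenyl]propan-1-ol F2. This alcohol is cyclised in a separate, boron-free operation with KH in DMF (rt → 60 °C) by intramolecular SNAr to 15.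

2. Step 5. The γ-sulfonyloxy benzylic alkoxide may undergo Grob-type fragmentation to aldehyde 7 and a vinyl ether. Sulfonylation may occur at the benzylic hydroxyl, or the electron-rich 2-aryloxetane may open under traces of acid during isolation. The fallback sets out from 10, avoids the four-membered ring and comes back at 15. Compound 10 is tosylated at the primary hydroxyl only (TsCl, Et3N, cat. Bu2SnO, CH2Cl2) and 11 is isolated. Its benzylic hydroxyl is silylated (TESOTf, 2,6-lutidine, CH2Cl2, −78 °C) to give (2R,3R)-2-(allyloxy)-3-(triethylsilyloxy)-3-[3,4,5-tris(benzyloxy)phenyl]propyl 4-methylbenzenesulfonate F3. The aryl Grignard reagent made from 13 and MgBr2·OEt2 is coupled with F3 under Li2CuCl4 catalysis (THF, −20 → 0 °C) to give [(1R,2R)-2-(allyloxy)-3-[2,4-bis(benzyloxy)-6-fluorophenyl]-1-[3,4,5-tris(benzyloxy)phenyl]propoxy]triethylsilane F4. TBAF in THF removes the silyl group to give the fluoro alcohol F2, which is cyclised with KH in DMF to 15.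

3. Step 10. The product dimer may be alkylated further or 20 may self-condense to oligomers. Attack may occur at C6 instead of C8, and ionisation may be slow at low temperature. The fallback sets out from 20 and comes back at 21. Compound 20 is treated with 2-mercaptobenzothiazole and BF3·OEt2 (CH2Cl2, −78 → 0 °C) to give the 4β-thioether (2R,3S,4S)-4-(1,3-benzothiazol-2-ylsulfanyl)-5,7-bis(benzyloxy)-2-[3,4-bis(benzyloxy)phenyl]chroman-3-ol F5. F5 is then activated with the thiophilic salt AgBF4 in THF at 0 °C in the presence of 17. This soft activation is expected to ionise only the thioether, so that near-stoichiometric amounts of the two partners should give 21 with less chain extension.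

Further compounds
F1 | step 6 | 1,5-bis(benzyloxy)-2-bromo-3-fluorobenzene | Fc1cc(OCc2ccccc2)cc(OCc2ccccc2)c1Br
F2 | step 6 | (1R,2R)-2-(allyloxy)-3-[2,4-bis(benzyloxy)-6-fluorophenyl]-1-[3,4,5-tris(benzyloxy)phenyl]propan-1-ol | O[C@H](c1cc(OCc2ccccc2)c(OCc2ccccc2)c(OCc2ccccc2)c1)[C@H](OCC=C)Cc1c(F)cc(OCc2ccccc2)cc1OCc1ccccc1
F3 | step 5 | (2R,3R)-2-(allyloxy)-3-(triethylsilyloxy)-3-[3,4,5-tris(benzyloxy)phenyl]propyl 4-methylbenzenesulfonate | CC[Si](CC)(CC)O[C@H](c1cc(OCc2ccccc2)c(OCc2ccccc2)c(OCc2ccccc2)c1)[C@H](OCC=C)COS(=O)(=O)c1ccc(C)cc1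
F4 | step 5 | [(1R,2R)-2-(allyloxy)-3-[2,4-bis(benzyloxy)-6-fluorophenyl]-1-[3,4,5-tris(benzyloxy)phenyl]propoxy]triethylsilane | CC[Si](CC)(CC)O[C@H](c1cc(OCc2ccccc2)c(OCc2ccccc2)c(OCc2ccccc2)c1)[C@H](OCC=C)Cc1c(F)cc(OCc2ccccc2)cc1OCc1ccccc1
F5 | step 10 | (2R,3S,4S)-4-(1,3-benzothiazol-2-ylsulfanyl)-5,7-bis(benzyloxy)-2-[3,4-bis(benzyloxy)phenyl]chroman-3-ol | O[C@@H]1[C@@H](Sc2nc3ccccc3s2)c2c(OCc3ccccc3)cc(OCc3ccccc3)cc2O[C@@H]1c1ccc(OCc2ccccc2)c(OCc2ccccc2)c1
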